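A direct plan would build the catechol ring from open-chain material and aromatise it only at the very end.
Hept-6-ynoic acid A1 would be converted by Weinreb amide formation and enyne cross-metathesis into diene amide A2, and addition of a C15 organomagnesium chain would give diene ketone A3.
A Diels–Alder reaction of A3 with vinylene carbonate A4 would give cis-fused carbonate A5, methanolysis would give cis-diol A6, and a double Swern-type oxidation with tautomerisation would give the target.
Its weakest steps would be:
- The cycloaddition of A3 with A4: the dienophile is sluggish and would need about 170 °C and a large excess, conditions under which a 2-alkylbutadiene dimerises and polymerises; two stereocentres would be set only to be erased.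
- The oxidative aromatisation of A6: the free catechol would appear in the presence of activated sulfoxide and amine base, where half-oxidation, methylthiomethylation and quinone formation compete, at the last step with all material invested.
- The plan as a whole: six linear steps from A1, most of them spent on constructing a benzene ring that can be bought with both oxygens in place.

**Retrosynthetic overview of the new route**

The feature used is the tetramethylene tether C1–C4 between the catechol ring and the C5 ketone: its central C2–C3 bond has C1 and the arene on one side and C4 and the carbonyl on the other, so cutting it gives two 3-substituted propanoic acids.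
1-Bromopentadecane 1 and succinic anhydride 2 would give the ketone half, 4-oxononadecanoic acid 4, in one step (C5–C6 bond); the arene half is commercial 3-(3,4-dimethoxyphenyl)propanoic acid 6.
Both acids would be activated as N-hydroxyphthalimide esters and joined by a nickel-electrocatalysed doubly decarboxylative sp3–sp3 coupling at a cathode, with the ketone unmasked.
No ring is formed at any stage, because the aromatic ring is bought; the high-temperature cycloaddition, the throw-away stereocentres and the oxidative aromatisation therefore do not arise, and the only late operation is cleavage of two methyl ethers.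

Key step: step 4

Remark: the target has no stereocentre. The catechol is carried as its dimethyl ether because free phenols would interfere with the carbodiimide activation and with the silver salt of the key step.

**Route**

Step 1
Reactants: 1 1-bromopentadecane; 2 succinic anhydride
Product: 4 4-oxononadecanoic acid, via pentadecylmagnesium bromide 3 (not isolated)
Conditions: 1 (1.0 equiv), Mg turnings (1.2 equiv), I2 (cat.), THF, reflux; add slowly to 2 (2.0 equiv), THF, −78 °C to rt; 1 M HCl; acid–base extraction
Reagents that add atoms: none
Why: Grignard formation followed by ring-opening mono-acylation of a cyclic anhydride, in which the first adduct is a magnesium carboxylate whose ketone reacts only slowly at low temperature and inverse addition to excess 2 keeps the Grignard reagent the limiting species, so that γ-keto acid 4 should be obtained after acidification.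

Step 2
Reactants: 4 4-oxononadecanoic acid
Product: 5 1,3-dioxoisoindolin-2-yl 4-oxononadecanoate
Conditions: N-hydroxyphthalimide (1.1 equiv), N,N'-diisopropylcarbodiimide (1.1 equiv), DMAP (0.1 equiv), CH2Cl2, 0 °C to rt
Reagents that add atoms: N-hydroxyphthalimide, O=C1c2ccccc2C(=O)N1O
Why: Steglich-type carbodiimide esterification, in which the acid is activated as its O-acylisourea and acylates N-hydroxyphthalimide under DMAP catalysis, the γ-ketone being a spectator as in the known N-hydroxyphthalimide ester of levulinic acid.

Step 3
Reactants: 6 3-(3,4-dimethoxyphenyl)propanoic acid
Product: 7 1,3-dioxoisoindolin-2-yl 3-(3,4-dimethoxyphenyl)propanoate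
Conditions: N-hydroxyphthalimide (1.1 equiv), N,N'-diisopropylcarbodiimide (1.1 equiv), DMAP (0.1 equiv), CH2Cl2, 0 °C to rt
Reagents that add atoms: N-hydroxyphthalimide, O=C1c2ccccc2C(=O)N1O
Why: Steglich-type carbodiimide esterification of a simple primary acid with N-hydroxyphthalimide, which should give the crystalline redox-active ester without touching the aryl methyl ethers.

Step 4
Reactants: 5 1,3-dioxoisoindolin-2-yl 4-oxononadecanoate; 7 1,3-dioxoisoindolin-2-yl 3-(3,4-dimethoxyphenyl)propanoate
Product: 8 1-(3,4-dimethoxyphenyl)icosan-5-one
Conditions: 5 (1.0 equiv), 7 (3.0 equiv), NiCl2·6H2O (20 mol%), 2,2':6',2''-terpyridine (20 mol%), AgNO3 (0.3 equiv), NaI (electrolyte), NMP, undivided cell, sacrificial Mg anode, reticulated vitreous carbon cathode, constant current, rt, Ar; 1 M HCl work-up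
Reagents that add atoms: none
Why: Nickel-electrocatalysed doubly decarboxylative coupling of two redox-active esters, the reductive relative of a mixed Kolbe electrolysis: cathodically generated low-valent nickel–terpyridine transfers single electrons to 5 and 7, each ester radical anion loses phthalimide anion and CO2, and the two primary radicals (the 3-oxoalkyl radical from 5 and the 2-arylethyl radical from 7) are captured in turn by nickel to give a dialkylnickel species that reductively eliminates with formation of the C2–C3 bond of the chain. The closest known reaction type is this same nickel-catalysed coupling of two N-hydroxyphthalimide esters of primary acids at a cathode coated in the flask with silver metal from AgNO3, a reaction of a kind that should tolerate ketones and ethers. No ring is closed and no stereocentre is formed. The step needs cross- over homo-coupling, which the threefold excess of the cheap one-step ester 7 should favour statistically and the different polarity of the two symmetrical homodimers should make separable, and it needs chemoselectivity for the activated esters over the C5 ketone, which should follow from the much less negative reduction potential of an N-acyloxyphthalimide compared with a dialkyl ketone. Because the counter-reaction is dissolution of the magnesium anode, the electron-rich dimethoxybenzene ring never meets an oxidising potential, which is what rules out a classical anodic Kolbe coupling for this pair of acids. The terpyridine ligand should hold back β-hydride elimination from the alkylnickel intermediates, which would otherwise lead to a vinyl ketone and a styrene.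

Step 5
Reactants: 8 1-(3,4-dimethoxyphenyl)icosan-5-one
Product: 10 1-(3,4-dihydroxyphenyl)icosan-5-one, via cyclic bromoborate ester 9 (not isolated)
Conditions: BBr3 (4 equiv, 1 M in CH2Cl2), CH2Cl2, −78 °C to 0 °C, Ar; then ice-water, 0 °C; work-up with degassed solvents under Ar
Reagents that add atoms: none
Why: Lewis acid ether cleavage (BBr3 demethylation), in which each aryl methyl ether–BBr3 adduct loses bromomethane by attack of bromide on the methyl group, the two oxygens end in cyclic bromoborate 9 and water hydrolyses it to the catechol, while one equivalent of BBr3 is merely complexed by the ketone oxygen and released on hydrolysis, and argon keeps the catechol from air oxidation.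

**Compound list**

1 | 1-bromopentadecane | CCCCCCCCCCCCCCCBr | starting material
2 | succinic anhydride (oxolane-2,5-dione) | O=C1CCC(=O)O1 | starting material
3 | pentadecylmagnesium bromide (formed in the flask, not isolated) | CCCCCCCCCCCCCCC[Mg]Br | intermediate
4 | 4-oxononadecanoic acid | CCCCCCCCCCCCCCCC(=O)CCC(O)=O | intermediate
5 | 1,3-dioxoisoindolin-2-yl 4-oxononadecanoate (N-hydroxyphthalimide ester of 4) | CCCCCCCCCCCCCCCC(=O)CCC(=O)ON1C(=O)c2ccccc2C1=O | intermediate
6 | 3-(3,4-dimethoxyphenyl)propanoic acid | COc1ccc(CCC(O)=O)cc1OC | starting material
7 | 1,3-dioxoisoindolin-2-yl 3-(3,4-dimethoxyphenyl)propanoate (N-hydroxyphthalimide ester of 6) | COc1ccc(CCC(=O)ON2C(=O)c3ccccc3C2=O)cc1OC | intermediate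
8 | 1-(3,4-dimethoxyphenyl)icosan-5-one | CCCCCCCCCCCCCCCC(=O)CCCCc1ccc(OC)c(OC)c1 | intermediate
9 | 2-bromo-5-(5-oxoicosyl)-1,3,2-benzodioxaborole (formed in the flask, not isolated) | CCCCCCCCCCCCCCCC(=O)CCCCc1ccc2OB(Br)Oc2c1 | intermediate
10 | 1-(3,4-dihydroxyphenyl)icosan-5-one | CCCCCCCCCCCCCCCC(=O)CCCCc1ccc(O)c(O)c1 | target

**Step count and risks**

Total step count: 5. Longest linear sequence: 4 steps (steps 1, 2, 4 and 5; step 3 is a one-step side branch).

Steps most likely to fail:

Step 4 (key step). The cross-coupling may lose out to homodimerisation of each radical, to premature reduction of the esters to the alkanes, or to β-hydride elimination at nickel. The fallback sets out from ester 5 and comes back to the route at 8. Commercial 4-(2-bromoethyl)-1,2-dimethoxybenzene F1 would be converted with Mg turnings in THF into [2-(3,4-dimethoxyphenyl)ethyl]magnesium bromide F2 and transmetalated completely with ZnCl2 (0.5 equiv) to bis[2-(3,4-dimethoxyphenyl)ethyl]zinc F3. F3 would then be coupled with 5 in a nickel-catalysed decarboxylative Negishi-type alkyl–alkyl coupling (NiCl2·glyme, 4,4'-di-tert-butyl-2,2'-bipyridine, THF/DMF, rt), a reaction that uses only one radical precursor and so removes the statistical problem.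

Step 1. The Grignard reagent may add a second time to the first-formed keto carboxylate, and conversion may be poor because the anhydride is sparingly soluble in cold THF. The fallback sets out from Grignard reagent 3 and comes back at 4, and it forms the C4–C5 bond in place of the C5–C6 bond. Formylation of 3 with DMF (THF, 0 °C, then dilute HCl) would give hexadecanal F4, which is also commercially available. A Stetter reaction of F4 with methyl acrylate (3-benzyl-5-(2-hydroxyethyl)-4-methylthiazolium chloride, Et3N, 1,4-dioxane, 80 °C) would give methyl 4-oxononadecanoate F5, and saponification (LiOH, THF/H2O, then HCl) would give 4.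

Step 5. Ether cleavage may stop at the monomethyl ethers, the strong Lewis acid may trigger aldol-type self-condensation at the ketone, and the product may oxidise in air during work-up. The fallback sets out from ester 5 and comes back at target 10, replacing the methyl ethers by benzyl ethers that are removed under neutral conditions. Commercially available 3-[3,4-bis(benzyloxy)phenyl]propanoic acid F6 would be converted as in step 3 into 1,3-dioxoisoindolin-2-yl 3-[3,4-bis(benzyloxy)phenyl]propanoate F7. F7 would be coupled with 5 under the conditions of step 4 to give 1-[3,4-bis(benzyloxy)phenyl]icosan-5-one F8, and hydrogenolysis (H2 1 atm, Pd/C, EtOAc, rt), which leaves a dialkyl ketone untouched, would give 10.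

**Further compounds**

F1 | step 4 | 4-(2-bromoethyl)-1,2-dimethoxybenzene | COc1ccc(CCBr)cc1OC
F2 | step 4 | [2-(3,4-dimethoxyphenyl)ethyl]magnesium bromide | COc1ccc(CC[Mg]Br)cc1OC
F3 | step 4 | bis[2-(3,4-dimethoxyphenyl)ethyl]zinc | COc1ccc(CC[Zn]CCc2ccc(OC)c(OC)c2)cc1OC
F4 | step 1 | hexadecanal | CCCCCCCCCCCCCCCC=O
F5 | step 1 | methyl 4-oxononadecanoate | CCCCCCCCCCCCCCCC(=O)CCC(=O)OC
F6 | step 5 | 3-[3,4-bis(benzyloxy)phenyl]propanoic acid | OC(=O)CCc1ccc(OCc2ccccc2)c(OCc2ccccc2)c1
F7 | step 5 | 1,3-dioxoisoindolin-2-yl 3-[3,4-bis(benzyloxy)phenyl]propanoate | O=C(CCc1ccc(OCc2ccccc2)c(OCc2ccccc2)c1)ON1C(=O)c2ccccc2C1=O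
F8 | step 5 | 1-[3,4-bis(benzyloxy)phenyl]icosan-5-one | CCCCCCCCCCCCCCCC(=O)CCCCc1ccc(OCc2ccccc2)c(OCc2ccccc2)c1
A1 | direct plan | hept-6-ynoic acid | C#CCCCCC(O)=O
A2 | direct plan | N-methoxy-N-methyl-6-methylideneoct-7-enamide | C=CC(=C)CCCCC(=O)N(C)OC
A3 | direct plan | 3-methylidenetricos-1-en-8-one | C=CC(=C)CCCCC(=O)CCCCCCCCCCCCCCC
A4 | direct plan | vinylene carbonate (1,3-dioxol-2-one) | O=C1OC=CO1
A5 | direct plan | cis-5-(5-oxoicosyl)-3a,4,7,7a-tetrahydro-1,3-benzodioxol-2-one, racemic (3aR*,7aS*), one enantiomer drawn | CCCCCCCCCCCCCCCC(=O)CCCCC1=CC[C@H]2OC(=O)O[C@H]2C1
A6 | direct plan | cis-4-(5-oxoicosyl)cyclohex-4-ene-1,2-diol, racemic (1R*,2S*), one enantiomer drawn | CCCCCCCCCCCCCCCC(=O)CCCCC1=CC[C@@H](O)[C@@H](O)C1
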